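**Retrosynthetic overview**
1. Target ⇐ chemoselective opening of the 6α,12-lactone of ester 27; the C8 side chain comes from DCC coupling with silyl-protected 2-(hydroxymethyl)acrylic acid 25.
2. Lactone diol aldehyde 22 ⇐ one hydroboration of dienone 16 (sets C1, C7, C8 and delivers C15), then α-methylenation and C15 oxidation with C4 equilibration.
3. Ring A ⇐ SmI2 Barbier closure (C1–C2) of bromo-aldehyde 12; the C4–O stereocentre is then converted to C4=CH2.
4. Ring B and the γ-lactone (key step) ⇐ intermolecular Diels–Alder of 2-silyloxy-4-vinylfuran 10 with (S,E)-enal 6 (sets C5, C6, C10).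
5. Ring order: B (with lactone) by cycloaddition, then A by Barbier cyclisation; the only purchased stereocentre is that of (S)-α-hydroxy-γ-butyrolactone 1 (from L-malic acid).

Assumption/convention: eudesmane numbering is used for all bi- and tricyclic compounds (C14 = angular methyl on C10; β = same face as C14, α = opposite face); 1, 5, 7, 8 and 23 are taken as purchasable.

**Step 1**
Reactants: 1 (S)-α-hydroxy-γ-butyrolactone
Product: 2 ethyl (S)-4-bromo-2-hydroxybutanoate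
Conditions: HBr (g), EtOH, 0 °C → rt
Reagents that add atoms: hydrogen bromide, Br; ethanol, CCO
Why: Acid-mediated lactone opening, with SN2 attack of bromide at the γ-CH2 and Fischer esterification (the classical γ-lactone → ethyl 4-bromobutanoate reaction); the carbinol stereocentre is not involved.

**Step 2**
Reactants: 2 ethyl (S)-4-bromo-2-hydroxybutanoate
Product: 3 ethyl (S)-4-bromo-2-[(tert-butyldimethylsilyl)oxy]butanoate
Conditions: TBSCl, imidazole, DMF, rt
Reagents that add atoms: tert-butyldimethylsilyl chloride, CC(C)(C)[Si](C)(C)Cl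
Why: Standard Corey silylation of the secondary alcohol; the bulky OTBS group later serves as the stereocontrol element.

**Step 3**
Reactants: 3 ethyl (S)-4-bromo-2-[(tert-butyldimethylsilyl)oxy]butanoate
Product: 4 (S)-4-bromo-2-[(tert-butyldimethylsilyl)oxy]butanal
Conditions: DIBAL-H, CH2Cl2, −78 °C; Rochelle salt
Reagents that add atoms: none
Why: Low-temperature DIBAL-H partial reduction of the ester stops at the aldehyde (stable aluminium hemiacetal) without touching the bromide or epimerising the α-silyloxy centre.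

**Step 4**
Reactants: 4 (S)-4-bromo-2-[(tert-butyldimethylsilyl)oxy]butanal; 5 2-(triphenylphosphoranylidene)propanal
Product: 6 (S,E)-6-bromo-4-[(tert-butyldimethylsilyl)oxy]-2-methylhex-2-enal
Conditions: PhH, 80 °C
Reagents that add atoms: none
Why: Wittig olefination with the formyl-stabilised ylide is E-selective and neutral, so the allylic stereocentre is preserved in the 2-methyl-enal dienophile.

**Step 5**
Reactants: 7 4-bromofuran-2(5H)-one; 8 tributyl(vinyl)stannane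
Product: 9 4-vinylfuran-2(5H)-one
Conditions: Pd(PPh3)4 (5 mol %), PhMe, 90 °C
Reagents that add atoms: none
Why: Stille cross-coupling of the vinylogous acyl bromide installs the vinyl group under neutral conditions that leave the butenolide intact.

**Step 6**
Reactants: 9 4-vinylfuran-2(5H)-one
Product: 10 tert-butyldimethyl[(4-vinylfuran-2-yl)oxy]silane
Conditions: TBSOTf, Et3N, CH2Cl2, 0 °C
Reagents that add atoms: tert-butyldimethylsilyl trifluoromethanesulfonate, CC(C)(C)[Si](C)(C)OS(=O)(=O)C(F)(F)F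
Why: Soft enolisation and O-silylation (γ-deprotonation) aromatises the butenolide to the electron-rich 2-silyloxyfuran, whose furan C5=C4 bond and vinyl group form the exocyclic diene.

**Step 7**
Reactants: 6 (S,E)-6-bromo-4-[(tert-butyldimethylsilyl)oxy]-2-methylhex-2-enal; 10 tert-butyldimethyl[(4-vinylfuran-2-yl)oxy]silane
Product: 12 (4S)-2-bromo-4-[(tert-butyldimethylsilyl)oxy]-1-oxo-13,15-dinor-1,2-seco-5αH-eudesm-7-en-6α,12-olide, via silyl ketene acetal cycloadduct 11 (not isolated)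
Conditions: PhMe, BHT (cat.), 95 °C; then AcOH–THF–H2O, 0 °C
Reagents that add atoms: none
Why: Thermal normal-demand Diels–Alder reaction in which the nucleophilic furan C5 terminus bonds to the enal β-carbon and the vinyl CH2 to the methyl-bearing α-carbon; the endo-CHO transition state (bulky C4 side chain exo) with the E-alkene sets 5-H/6-H trans and 6-H cis to the C10 methyl, attack anti to the allylic OTBS in the A(1,3)-minimised conformer fixes the absolute sense, and buffered protonation at C11 gives the β,γ-unsaturated lactone.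

**Step 8**
Reactants: 12 (4S)-2-bromo-4-[(tert-butyldimethylsilyl)oxy]-1-oxo-13,15-dinor-1,2-seco-5αH-eudesm-7-en-6α,12-olide
Product: 13 4β-[(tert-butyldimethylsilyl)oxy]-1ξ-hydroxy-13,15-dinor-5αH-eudesm-7-en-6α,12-olide
Conditions: SmI2, HMPA, THF, 0 °C
Reagents that add atoms: none
Why: Samarium Barbier cyclisation (6-exo) of the primary bromide onto the neopentyl aldehyde closes ring A under non-basic conditions; C1 and C4 are trans on ring B (from the E-dienophile) so only the trans-decalin forms, and the C1 configuration is irrelevant because it is oxidised in step 10.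

**Step 9**
Reactants: 13 4β-[(tert-butyldimethylsilyl)oxy]-1ξ-hydroxy-13,15-dinor-5αH-eudesm-7-en-6α,12-olide
Product: 14 1ξ,4β-dihydroxy-13,15-dinor-5αH-eudesm-7-en-6α,12-olide
Conditions: HF·pyridine, pyridine, THF, rt
Reagents that add atoms: none
Why: Fluoride-mediated desilylation under mildly acidic conditions that do not isomerise the β,γ-unsaturated lactone.

**Step 10**
Reactants: 14 1ξ,4β-dihydroxy-13,15-dinor-5αH-eudesm-7-en-6α,12-olide
Product: 15 1,4-dioxo-13,15-dinor-5αH-eudesm-7-en-6α,12-olide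
Conditions: Dess–Martin periodinane, NaHCO3, CH2Cl2, rt
Reagents that add atoms: none
Why: Buffered Dess–Martin oxidation of both secondary alcohols; the neutral conditions avoid β-elimination of the lactone oxygen and leave the (thermodynamically preferred) trans ring fusion untouched.

**Step 11**
Reactants: 15 1,4-dioxo-13,15-dinor-5αH-eudesm-7-en-6α,12-olide
Product: 16 1-oxo-13-nor-5αH-eudesma-4(15),7-dien-6α,12-olide
Conditions: Zn, CH2Br2, TiCl4, THF–CH2Cl2, 0 °C → rt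
Reagents that add atoms: dibromomethane, BrCBr
Why: Takai–Lombardo methylenation is non-basic and chemoselective for the C4 ketone over the neopentyl C1 ketone (flanked by quaternary C10) and the lactone, so C15 is introduced without epimerisation or alkene migration.

**Step 12**
Reactants: 16 1-oxo-13-nor-5αH-eudesma-4(15),7-dien-6α,12-olide
Product: 17 1β,8α,15-trihydroxy-13-nor-4αH,5αH,7αH-eudesman-6α,12-olide
Conditions: BH3·THF (4 eq.), THF, 0 °C → rt; NaBO3·4H2O, THF–H2O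
Reagents that add atoms: sodium perborate, [Na+].[O-]OB=O
Why: Hydroboration–oxidation with concurrent ketone reduction, all from the α-face because the axial C10 methyl blocks the β-face: axial hydride delivery gives the equatorial 1β-OH, syn addition to the 7,8-alkene places boron on C8 and hydrogen on C7 (8α-OH, 7α-H, trans-lactone), and the 4(15)-methylene gives the 15-ol (its C4 configuration is corrected in step 14).

**Step 13**
Reactants: 17 1β,8α,15-trihydroxy-13-nor-4αH,5αH,7αH-eudesman-6α,12-olide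
Product: 20 1β,8α,15-trihydroxy-4αH,5αH,7αH-eudesm-11(13)-en-6α,12-olide, via Mannich base 18 (not isolated), via trimethylammonium iodide 19 (not isolated)
Conditions: LDA (4.3 eq.), THF, −78 °C; CH2=NMe2+ I−, −78 → 0 °C; then MeI, MeOH; aq. NaHCO3, CH2Cl2
Reagents that add atoms: N,N-dimethylmethyleneiminium iodide (Eschenmoser's salt), C=[N+](C)C.[I-]
Why: Eschenmoser α-methylenation (lactone enolate Mannich reaction, N-quaternisation, E1cB elimination), carried out with the hydroxyls as lithium alkoxides at low temperature; no stereocentre is created.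

**Step 14**
Reactants: 20 1β,8α,15-trihydroxy-4αH,5αH,7αH-eudesm-11(13)-en-6α,12-olide
Product: 22 1β,8α-dihydroxy-15-oxo-4βH,5αH,7αH-eudesm-11(13)-en-6α,12-olide, via axial 4β-formyl epimer 21 (not isolated)
Conditions: PhI(OAc)2, TEMPO (10 mol %), CH2Cl2, rt; then DBU (10 mol %), 0 °C
Reagents that add atoms: none
Why: TEMPO/PhI(OAc)2 oxidises only the primary alcohol, and base-mediated enolisation then moves the formyl group to the equatorial 4α-position (relief of the 1,3-diaxial clash with the C10 methyl), so C4 is set under thermodynamic control.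

**Step 15**
Reactants: 23 2-(hydroxymethyl)acrylic acid
Product: 25 2-{[(tert-butyldimethylsilyl)oxy]methyl}acrylic acid, via bis-silylated acid 24 (not isolated)
Conditions: TBSCl (2.2 eq.), imidazole, DMF, rt; then AcOH–THF–H2O
Reagents that add atoms: tert-butyldimethylsilyl chloride, CC(C)(C)[Si](C)(C)Cl
Why: Exhaustive silylation followed by selective hydrolysis of the much more labile silyl ester leaves the primary silyl ether.

**Step 16**
Reactants: 22 1β,8α-dihydroxy-15-oxo-4βH,5αH,7αH-eudesm-11(13)-en-6α,12-olide; 25 2-{[(tert-butyldimethylsilyl)oxy]methyl}acrylic acid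
Product: 26 8α-(2-{[(tert-butyldimethylsilyl)oxy]methyl}acryloyloxy)-1β-hydroxy-15-oxo-4βH,5αH,7αH-eudesm-11(13)-en-6α,12-olide
Conditions: DCC, DMAP (cat.), CH2Cl2, −10 °C
Reagents that add atoms: none
Why: Steglich esterification; the 8α-OH is acylated in preference to the neopentylic 1β-OH, which is shielded by the quaternary C10, and configuration at C8 is retained.

**Step 17**
Reactants: 26 8α-(2-{[(tert-butyldimethylsilyl)oxy]methyl}acryloyloxy)-1β-hydroxy-15-oxo-4βH,5αH,7αH-eudesm-11(13)-en-6α,12-olide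
Product: 27 8α-[2-(hydroxymethyl)acryloyloxy]-1β-hydroxy-15-oxo-4βH,5αH,7αH-eudesm-11(13)-en-6α,12-olide
Conditions: HF·pyridine, pyridine, THF, 0 °C
Reagents that add atoms: none
Why: Buffered fluoride desilylation of the primary allylic silyl ether is compatible with the aldehyde, both acrylate units and the lactone.

**Step 18**
Reactants: 27 8α-[2-(hydroxymethyl)acryloyloxy]-1β-hydroxy-15-oxo-4βH,5αH,7αH-eudesm-11(13)-en-6α,12-olide
Product: 29 1β,6α-dihydroxy-8α-[2-(hydroxymethyl)acryloyloxy]-15-oxo-4βH,5αH,7αH-eudesm-11(13)-en-12-oic acid (CNP0599450.1), via lithium carboxylate 28 (not isolated)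
Conditions: LiOH (1.1 eq.), THF–H2O, 0 °C; then 0.1 M HCl to pH 4–5, 0 °C
Reagents that add atoms: lithium hydroxide (aqueous), [Li+].[OH-]
Why: Saponification of the strained trans-fused α-methylene-γ-lactone is much faster than that of the hindered secondary α-substituted acrylate ester, and cold acidification to pH 4–5 gives the free γ-hydroxy acid (cf. santoninic acid) without touching any stereocentre.

**Compound list**
1 | (S)-3-hydroxydihydrofuran-2(3H)-one, (S)-α-hydroxy-γ-butyrolactone | O[C@H]1CCOC1=O | starting material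
2 | ethyl (S)-4-bromo-2-hydroxybutanoate | CCOC(=O)[C@@H](O)CCBr | intermediate
3 | ethyl (S)-4-bromo-2-[(tert-butyldimethylsilyl)oxy]butanoate | CCOC(=O)[C@@H](O[Si](C)(C)C(C)(C)C)CCBr | intermediate
4 | (S)-4-bromo-2-[(tert-butyldimethylsilyl)oxy]butanal | O=C[C@@H](O[Si](C)(C)C(C)(C)C)CCBr | intermediate
5 | 2-(triphenylphosphoranylidene)propanal | CC(C=O)=P(c1ccccc1)(c1ccccc1)c1ccccc1 | starting material
6 | (S,E)-6-bromo-4-[(tert-butyldimethylsilyl)oxy]-2-methylhex-2-enal | O=C/C(C)=C/[C@@H](O[Si](C)(C)C(C)(C)C)CCBr | intermediate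
7 | 4-bromofuran-2(5H)-one | O=C1C=C(Br)CO1 | starting material
8 | tributyl(vinyl)stannane | C=C[Sn](CCCC)(CCCC)CCCC | starting material
9 | 4-vinylfuran-2(5H)-one | C=CC1=CC(=O)OC1 | intermediate
10 | tert-butyldimethyl[(4-vinylfuran-2-yl)oxy]silane | C=Cc1coc(O[Si](C)(C)C(C)(C)C)c1 | intermediate
11 | cycloadduct as O-silyl ketene acetal: (6R,7S,7aR)-7-[(1S)-3-bromo-1-(TBS-oxy)propyl]-2-(TBS-oxy)-6-methyl-5,6,7,7a-tetrahydro-1-benzofuran-6-carbaldehyde | C1C=C2C=C(O[Si](C)(C)C(C)(C)C)O[C@@H]2[C@@H]([C@@H](O[Si](C)(C)C(C)(C)C)CCBr)[C@]1(C)C=O | intermediate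
12 | (4S)-2-bromo-4-[(tert-butyldimethylsilyl)oxy]-1-oxo-13,15-dinor-1,2-seco-5αH-eudesm-7-en-6α,12-olide = (6R,7S,7aR)-7-[(1S)-3-bromo-1-(TBS-oxy)propyl]-6-methyl-2-oxo-2,3,5,6,7,7a-hexahydro-1-benzofuran-6-carbaldehyde (6β-H, 10β-CH3, 10α-CHO) | C1C=C2CC(=O)O[C@@H]2[C@@H]([C@@H](O[Si](C)(C)C(C)(C)C)CCBr)[C@]1(C)C=O | intermediate
13 | 4β-[(tert-butyldimethylsilyl)oxy]-1ξ-hydroxy-13,15-dinor-5αH-eudesm-7-en-6α,12-olide | C1C=C2CC(=O)O[C@@H]2[C@H]3[C@@H](O[Si](C)(C)C(C)(C)C)CCC(O)[C@]13C | intermediate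
14 | 1ξ,4β-dihydroxy-13,15-dinor-5αH-eudesm-7-en-6α,12-olide | C1C=C2CC(=O)O[C@@H]2[C@H]3[C@@H](O)CCC(O)[C@]13C | intermediate
15 | 1,4-dioxo-13,15-dinor-5αH-eudesm-7-en-6α,12-olide | C1C=C2CC(=O)O[C@@H]2[C@H]3C(=O)CCC(=O)[C@]13C | intermediate
16 | 1-oxo-13-nor-5αH-eudesma-4(15),7-dien-6α,12-olide | C1C=C2CC(=O)O[C@@H]2[C@H]3C(=C)CCC(=O)[C@]13C | intermediate
17 | 1β,8α,15-trihydroxy-13-nor-4αH,5αH,7αH-eudesman-6α,12-olide (CH2OH on C4 β, axial) | O[C@H]1C[C@]2(C)[C@@H]([C@H]3OC(=O)C[C@H]13)[C@@H](CO)CC[C@H]2O | intermediate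
18 | 13-(dimethylamino)-1β,8α,15-trihydroxy-4αH,5αH,7αH,11ξH-eudesman-6α,12-olide (Mannich base) | O[C@H]1C[C@]2(C)[C@@H]([C@H]3OC(=O)C(CN(C)C)[C@H]13)[C@@H](CO)CC[C@H]2O | intermediate
19 | N,N,N-trimethylammonium iodide of 18 | O[C@H]1C[C@]2(C)[C@@H]([C@H]3OC(=O)C(C[N+](C)(C)C)[C@H]13)[C@@H](CO)CC[C@H]2O.[I-] | intermediate
20 | 1β,8α,15-trihydroxy-4αH,5αH,7αH-eudesm-11(13)-en-6α,12-olide | O[C@H]1C[C@]2(C)[C@@H]([C@H]3OC(=O)C(=C)[C@H]13)[C@@H](CO)CC[C@H]2O | intermediate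
21 | 1β,8α-dihydroxy-15-oxo-4αH,5αH,7αH-eudesm-11(13)-en-6α,12-olide (4β-CHO, axial) | O[C@H]1C[C@]2(C)[C@@H]([C@H]3OC(=O)C(=C)[C@H]13)[C@@H](C=O)CC[C@H]2O | intermediate
22 | 1β,8α-dihydroxy-15-oxo-4βH,5αH,7αH-eudesm-11(13)-en-6α,12-olide (4α-CHO, equatorial) | O[C@H]1C[C@]2(C)[C@@H]([C@H]3OC(=O)C(=C)[C@H]13)[C@H](C=O)CC[C@H]2O | intermediate
23 | 2-(hydroxymethyl)acrylic acid | C=C(CO)C(=O)O | starting material
24 | tert-butyldimethylsilyl 2-{[(tert-butyldimethylsilyl)oxy]methyl}acrylate | C=C(CO[Si](C)(C)C(C)(C)C)C(=O)O[Si](C)(C)C(C)(C)C | intermediate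
25 | 2-{[(tert-butyldimethylsilyl)oxy]methyl}acrylic acid | C=C(CO[Si](C)(C)C(C)(C)C)C(=O)O | intermediate
26 | 8α-(2-{[(tert-butyldimethylsilyl)oxy]methyl}acryloyloxy)-1β-hydroxy-15-oxo-4βH,5αH,7αH-eudesm-11(13)-en-6α,12-olide | C=C(CO[Si](C)(C)C(C)(C)C)C(=O)O[C@H]1C[C@]2(C)[C@@H]([C@H]3OC(=O)C(=C)[C@H]13)[C@H](C=O)CC[C@H]2O | intermediate
27 | 8α-[2-(hydroxymethyl)acryloyloxy]-1β-hydroxy-15-oxo-4βH,5αH,7αH-eudesm-11(13)-en-6α,12-olide | C=C(CO)C(=O)O[C@H]1C[C@]2(C)[C@@H]([C@H]3OC(=O)C(=C)[C@H]13)[C@H](C=O)CC[C@H]2O | intermediate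
28 | lithium 1β,6α-dihydroxy-8α-[2-(hydroxymethyl)acryloyloxy]-15-oxo-4βH,5αH,7αH-eudesm-11(13)-en-12-oate | C=C(CO)C(=O)O[C@H]1C[C@]2(C)[C@@H]([C@@H](O)[C@@H]1C(=C)C(=O)[O-])[C@H](C=O)CC[C@H]2O.[Li+] | intermediate
29 | 1β,6α-dihydroxy-8α-[2-(hydroxymethyl)acryloyloxy]-15-oxo-4βH,5αH,7αH-eudesm-11(13)-en-12-oic acid (CNP0599450.1) | C=C(CO)C(=O)O[C@H]1C[C@]2(C)[C@@H]([C@@H](O)[C@@H]1C(=C)C(=O)O)[C@H](C=O)CC[C@H]2O | target

**Totals**
Total step count: 18. Longest linear sequence: 15 steps (1–4, 7–14, 16–18); steps 5–6 (diene) and 15 (side-chain acid) are convergent branches.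

**Three steps most likely to fail**

Step 7 (key cycloaddition: face and endo selectivity of an acyclic enal, possible carbonyl addition). The fallback sets out from 6 and returns at 15. Ring A is closed before the cycloaddition: SmI2/HMPA cyclises 6 to (4S)-4-[(tert-butyldimethylsilyl)oxy]-2-methylcyclohex-2-en-1-ol F1, which MnO2 oxidises to (S)-4-[(tert-butyldimethylsilyl)oxy]-2-methylcyclohex-2-en-1-one F2. A Lewis-acid-promoted (Me2AlCl or ZnBr2) endo [4+2] reaction of this rigid enone with diene 10, anti to the silyloxy group, gives the cis-fused O-silyl ketene acetal cycloadduct F3. Mild acid hydrolysis gives 4β-[(tert-butyldimethylsilyl)oxy]-1-oxo-13,15-dinor-5βH-eudesm-7-en-6α,12-olide F4. HF·pyridine gives 4β-hydroxy-1-oxo-13,15-dinor-5βH-eudesm-7-en-6α,12-olide F5, and Dess–Martin oxidation gives 1,4-dioxo-13,15-dinor-5βH-eudesm-7-en-6α,12-olide F6. Acid-catalysed (p-TsOH) enolisation of the C4 ketone then epimerises C5 to the trans-fused dione 15.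

Step 16 (discrimination of 8α-OH from 1β-OH in the acylation). The fallback sets out from 22 and returns at 27. A silyl relay replaces direct selective acylation: TESOTf/2,6-lutidine converts 22 into 1β,8α-bis[(triethylsilyl)oxy]-15-oxo-4βH-eudesm-11(13)-en-6α,12-olide F7. PPTS/MeOH at 0 °C removes only the less hindered 8-O-silyl group to give 8α-hydroxy-1β-[(triethylsilyl)oxy]-15-oxo-4βH-eudesm-11(13)-en-6α,12-olide F8. DCC/DMAP coupling with 25 gives 8α-(2-{[(tert-butyldimethylsilyl)oxy]methyl}acryloyloxy)-1β-[(triethylsilyl)oxy]-15-oxo-4βH-eudesm-11(13)-en-6α,12-olide F9, and the HF·pyridine treatment of step 17 removes both silyl groups to give 27.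

Step 18 (chemoselective lactone opening beside the acrylate ester, and relactonisation or acyl migration on work-up). The fallback sets out from 22 and returns at 29. The lactone is opened before the side-chain ester exists, and the acid is carried as an allyl ester:
- TESCl/imidazole protects the more accessible 8-OH to give 1β-hydroxy-8α-[(triethylsilyl)oxy]-15-oxo-4βH-eudesm-11(13)-en-6α,12-olide F10.
- LiOH opens the lactone to lithium 1β,6α-dihydroxy-8α-[(triethylsilyl)oxy]-15-oxo-4βH-eudesm-11(13)-en-12-oate F11, which is alkylated in the same flask (allyl bromide, DMF) to allyl 1β,6α-dihydroxy-8α-[(triethylsilyl)oxy]-15-oxo-4βH-eudesm-11(13)-en-12-oate F12.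
- TBSOTf/2,6-lutidine gives allyl 1β,6α-bis[(tert-butyldimethylsilyl)oxy]-8α-[(triethylsilyl)oxy]-15-oxo-4βH-eudesm-11(13)-en-12-oate F13.
- PPTS/MeOH removes the triethylsilyl group to give allyl 1β,6α-bis[(tert-butyldimethylsilyl)oxy]-8α-hydroxy-15-oxo-4βH-eudesm-11(13)-en-12-oate F14.
- DCC/DMAP coupling with 25 gives allyl 1β,6α-bis[(tert-butyldimethylsilyl)oxy]-8α-(2-{[(tert-butyldimethylsilyl)oxy]methyl}acryloyloxy)-15-oxo-4βH-eudesm-11(13)-en-12-oate F15.
- Pd(PPh3)4/morpholine removes the allyl group to give 1β,6α-bis[(tert-butyldimethylsilyl)oxy]-8α-(2-{[(tert-butyldimethylsilyl)oxy]methyl}acryloyloxy)-15-oxo-4βH-eudesm-11(13)-en-12-oic acid F16.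
- Pyridine-buffered HF·pyridine removes the three silyl ethers to give 29.

**Further compounds**
F1 | step 7 | (4S)-4-[(tert-butyldimethylsilyl)oxy]-2-methylcyclohex-2-en-1-ol (C1 epimers) | CC1=C[C@@H](O[Si](C)(C)C(C)(C)C)CCC1O
F2 | step 7 | (S)-4-[(tert-butyldimethylsilyl)oxy]-2-methylcyclohex-2-en-1-one | CC1=C[C@@H](O[Si](C)(C)C(C)(C)C)CCC1=O
F3 | step 7 | cis-fused cycloadduct as O-silyl ketene acetal (4β-OTBS, 1-oxo, 5βH, 12-OTBS, Δ7,Δ11) | C1C=C2C=C(O[Si](C)(C)C(C)(C)C)O[C@@H]2[C@@H]3[C@@H](O[Si](C)(C)C(C)(C)C)CCC(=O)[C@]13C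
F4 | step 7 | 4β-[(tert-butyldimethylsilyl)oxy]-1-oxo-13,15-dinor-5βH-eudesm-7-en-6α,12-olide | C1C=C2CC(=O)O[C@@H]2[C@@H]3[C@@H](O[Si](C)(C)C(C)(C)C)CCC(=O)[C@]13C
F5 | step 7 | 4β-hydroxy-1-oxo-13,15-dinor-5βH-eudesm-7-en-6α,12-olide | C1C=C2CC(=O)O[C@@H]2[C@@H]3[C@@H](O)CCC(=O)[C@]13C
F6 | step 7 | 1,4-dioxo-13,15-dinor-5βH-eudesm-7-en-6α,12-olide | C1C=C2CC(=O)O[C@@H]2[C@@H]3C(=O)CCC(=O)[C@]13C
F7 | step 16 | 1β,8α-bis[(triethylsilyl)oxy]-15-oxo-4βH-eudesm-11(13)-en-6α,12-olide | CC[Si](CC)(CC)O[C@H]1C[C@]2(C)[C@@H]([C@H]3OC(=O)C(=C)[C@H]13)[C@H](C=O)CC[C@H]2O[Si](CC)(CC)CC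
F8 | step 16 | 8α-hydroxy-1β-[(triethylsilyl)oxy]-15-oxo-4βH-eudesm-11(13)-en-6α,12-olide | O[C@H]1C[C@]2(C)[C@@H]([C@H]3OC(=O)C(=C)[C@H]13)[C@H](C=O)CC[C@H]2O[Si](CC)(CC)CC
F9 | step 16 | 8α-(2-{[(tert-butyldimethylsilyl)oxy]methyl}acryloyloxy)-1β-[(triethylsilyl)oxy]-15-oxo-4βH-eudesm-11(13)-en-6α,12-olide | C=C(CO[Si](C)(C)C(C)(C)C)C(=O)O[C@H]1C[C@]2(C)[C@@H]([C@H]3OC(=O)C(=C)[C@H]13)[C@H](C=O)CC[C@H]2O[Si](CC)(CC)CC
F10 | step 18 | 1β-hydroxy-8α-[(triethylsilyl)oxy]-15-oxo-4βH-eudesm-11(13)-en-6α,12-olide | CC[Si](CC)(CC)O[C@H]1C[C@]2(C)[C@@H]([C@H]3OC(=O)C(=C)[C@H]13)[C@H](C=O)CC[C@H]2O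
F11 | step 18 | lithium 1β,6α-dihydroxy-8α-[(triethylsilyl)oxy]-15-oxo-4βH-eudesm-11(13)-en-12-oate | CC[Si](CC)(CC)O[C@H]1C[C@]2(C)[C@@H]([C@@H](O)[C@@H]1C(=C)C(=O)[O-])[C@H](C=O)CC[C@H]2O.[Li+]
F12 | step 18 | allyl 1β,6α-dihydroxy-8α-[(triethylsilyl)oxy]-15-oxo-4βH-eudesm-11(13)-en-12-oate | CC[Si](CC)(CC)O[C@H]1C[C@]2(C)[C@@H]([C@@H](O)[C@@H]1C(=C)C(=O)OCC=C)[C@H](C=O)CC[C@H]2O
F13 | step 18 | allyl 1β,6α-bis[(tert-butyldimethylsilyl)oxy]-8α-[(triethylsilyl)oxy]-15-oxo-4βH-eudesm-11(13)-en-12-oate | CC[Si](CC)(CC)O[C@H]1C[C@]2(C)[C@@H]([C@@H](O[Si](C)(C)C(C)(C)C)[C@@H]1C(=C)C(=O)OCC=C)[C@H](C=O)CC[C@H]2O[Si](C)(C)C(C)(C)C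
F14 | step 18 | allyl 1β,6α-bis[(tert-butyldimethylsilyl)oxy]-8α-hydroxy-15-oxo-4βH-eudesm-11(13)-en-12-oate | O[C@H]1C[C@]2(C)[C@@H]([C@@H](O[Si](C)(C)C(C)(C)C)[C@@H]1C(=C)C(=O)OCC=C)[C@H](C=O)CC[C@H]2O[Si](C)(C)C(C)(C)C
F15 | step 18 | allyl 1β,6α-bis[(tert-butyldimethylsilyl)oxy]-8α-(2-{[(tert-butyldimethylsilyl)oxy]methyl}acryloyloxy)-15-oxo-4βH-eudesm-11(13)-en-12-oate | C=C(CO[Si](C)(C)C(C)(C)C)C(=O)O[C@H]1C[C@]2(C)[C@@H]([C@@H](O[Si](C)(C)C(C)(C)C)[C@@H]1C(=C)C(=O)OCC=C)[C@H](C=O)CC[C@H]2O[Si](C)(C)C(C)(C)C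
F16 | step 18 | 1β,6α-bis[(tert-butyldimethylsilyl)oxy]-8α-(2-{[(tert-butyldimethylsilyl)oxy]methyl}acryloyloxy)-15-oxo-4βH-eudesm-11(13)-en-12-oic acid | C=C(CO[Si](C)(C)C(C)(C)C)C(=O)O[C@H]1C[C@]2(C)[C@@H]([C@@H](O[Si](C)(C)C(C)(C)C)[C@@H]1C(=C)C(=O)O)[C@H](C=O)CC[C@H]2O[Si](C)(C)C(C)(C)C
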